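**Retrosynthetic overview**

1. Nortopsentin A (14) comes from its N1‑SEM derivative 13 by fluoride deprotection in the last step.
2. The strategy rests on the C2=C3 bond of each indole: the unsubstituted C2 is traced back to a formamide carbon and the imidazole‑bearing C3 to a diaryl ketone carbon, the two held ortho on a bromobenzene ring (Br para to the ketone becomes indole C6). Both pyrrole rings are closed together, last of all rings, by titanium‑mediated oxo‑amide coupling of the bis(keto‑formamide) 12.
3. 12 comes from the bis(aminoketone) 11 by formylation, 11 from the bis(2‑fluoroaryl ketone) 10 by SNAr with ammonia (fluorine is a metalation‑proof placeholder for nitrogen), and 10 from the diol 9 by oxidation.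
4. 9 comes from two additions of metalated 4‑iodo‑1‑SEM‑imidazole 4 to 4‑bromo‑2‑fluorobenzaldehyde 5: C2 by lithiation first, then C4 by iodine–magnesium exchange, the first carbinol being self‑protected as its alkoxide. 4 comes from 4‑iodoimidazole and SEMCl.

Key step: step 7

Remark: the target has no stereogenic element, so no configuration has to be set; the carbinol centres formed in steps 2 and 3 are carried as stereoisomer mixtures and are erased in step 4. (SEM = [2‑(trimethylsilyl)ethoxy]methyl.)

**Route**

Step 1
Reactants: 1 4‑iodo‑1H‑imidazole; 2 2‑(trimethylsilyl)ethoxymethyl chloride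
Product: 4 4‑iodo‑1‑{[2‑(trimethylsilyl)ethoxy]methyl}‑1H‑imidazole, via sodium 4‑iodoimidazolide 3 (not isolated)
Conditions: NaH, THF, 0 °C; then 2, 0 °C → rt; chromatography (removal of the minor N‑regioisomer)
Reagents that add atoms: none
Why: The ambident imidazolide is alkylated (SN2 N‑alkylation by the chloromethyl ether) mainly at the nitrogen remote from iodine, so the 1,4‑isomer needed for C2 and C4 functionalisation should be the main product.

Step 2
Reactants: 4 4‑iodo‑1‑SEM‑imidazole; 5 4‑bromo‑2‑fluorobenzaldehyde
Product: 7 (4‑bromo‑2‑fluorophenyl)(4‑iodo‑1‑SEM‑1H‑imidazol‑2‑yl)methanol (racemic), via 2‑lithio‑4‑iodo‑1‑SEM‑imidazole 6 (not isolated)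
Conditions: LDA, THF, −78 °C; then 5, −78 → −40 °C; aq. NH4Cl
Reagents that add atoms: none
Why: The C2–H between the two nitrogens is the most acidic proton and an amide base does not attack the C–I bond, so C2‑lithiation followed by 1,2‑addition to the aldehyde should give the carbinol, whose stereocentre is formed racemic and removed in step 4; the aldehyde level is chosen so that the product alkoxide is inert in the next metalation.

Step 3
Reactants: 7 (4‑bromo‑2‑fluorophenyl)(4‑iodo‑1‑SEM‑imidazol‑2‑yl)methanol; 5 4‑bromo‑2‑fluorobenzaldehyde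
Product: 9 1‑SEM‑1H‑imidazole‑2,4‑diyl bis[(4‑bromo‑2‑fluorophenyl)methanol] (diastereomer mixture), via C4‑chloromagnesio magnesium alkoxide 8 (not isolated)
Conditions: i‑PrMgCl (2.1 equiv), THF, −20 → 0 °C; then 5, 0 °C → rt; aq. NH4Cl
Reagents that add atoms: none
Why: The first equivalent deprotonates the hydroxyl group and the second undergoes iodine–magnesium exchange at the imidazole C4–I bond much faster than at the aryl C–Br bonds, after which the imidazol‑4‑yl Grignard reagent adds to the aldehyde (Grignard 1,2‑addition); the new carbinol centre is formed unselectively and is oxidised next.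

Step 4
Reactants: 9 1‑SEM‑imidazole‑2,4‑diyl bis[(4‑bromo‑2‑fluorophenyl)methanol]
Product: 10 1‑SEM‑1H‑imidazole‑2,4‑diyl bis[(4‑bromo‑2‑fluorophenyl)methanone]
Conditions: activated MnO2 (excess), CH2Cl2, reflux
Reagents that add atoms: none
Why: Both carbinols are flanked by an aryl and an imidazolyl ring, the substrate class for which MnO2 oxidation to diaryl ketones is reliable, and the stereocentres disappear.

Step 5
Reactants: 10 1‑SEM‑imidazole‑2,4‑diyl bis[(4‑bromo‑2‑fluorophenyl)methanone]
Product: 11 1‑SEM‑1H‑imidazole‑2,4‑diyl bis[(2‑amino‑4‑bromophenyl)methanone]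
Conditions: aq. NH3 (28 %), DMSO, 100–110 °C, sealed tube; aqueous work‑up
Reagents that add atoms: ammonia, N
Why: Each fluorine is ortho to an electron‑poor diaryl ketone and should be displaced by ammonia through a Meisenheimer intermediate (SNAr), fluoride being a far better leaving group in this mechanism than the bromide para to the carbonyl.

Step 6
Reactants: 11 1‑SEM‑imidazole‑2,4‑diyl bis[(2‑amino‑4‑bromophenyl)methanone]
Product: 12 1‑SEM‑1H‑imidazole‑2,4‑diyl bis[(4‑bromo‑2‑formamidophenyl)methanone]
Conditions: HCO2H/Ac2O (acetic formic anhydride formed beforehand at 50 °C), THF, 0 °C → rt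
Reagents that add atoms: acetic formic anhydride, CC(=O)OC=O
Why: The mixed anhydride transfers its formyl group selectively (N‑formylation at the more electrophilic formyl carbonyl) and is reactive enough for the weakly nucleophilic ortho‑acyl anilines, while the SEM‑blocked imidazole has no N–H to acylate.

Step 7
Reactants: 12 1‑SEM‑imidazole‑2,4‑diyl bis[(4‑bromo‑2‑formamidophenyl)methanone]
Product: 13 2,4‑bis(6‑bromo‑1H‑indol‑3‑yl)‑1‑SEM‑1H‑imidazole
Conditions: TiCl3, Zn dust (excess), THF, dilute, reflux; aq. EDTA/NaHCO3 work‑up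
Reagents that add atoms: none
Why: Low‑valent titanium formed in situ from TiCl3 and Zn transfers two electrons to each imidazolyl aryl ketone, the most easily reduced carbonyl, and the titanium‑bound ketyl carbon adds to the carbonyl of the ortho formamide; the resulting titanium diolate of the 2,3‑dihydroxyindoline gives up both oxygens to titanium and aromatises, so that each indole C2–C3 bond joins the former formyl carbon (C2, left unsubstituted) to the former ketone carbon (C3). The closest known reaction type is the Fürstner indole synthesis, the McMurry‑type reductive oxo‑amide coupling of 2‑acylamino aryl ketones, which is established for formamides and for azolyl aryl ketones. Each pyrrole ring closes by 5‑exo‑trig addition of the ketyl carbon to the formamide C=O, and the two closures are independent because the ketones sit on C2 and C4 of the imidazole and cannot reach each other. No stereocentre results, since both sp3 centres of the diolate are lost on aromatisation. The step needs chemoselectivity for intramolecular ketone–amide coupling over intermolecular pinacol/McMurry coupling, plain ketone reduction and reductive C–Br cleavage; this should be secured by the ortho placement of formamide and ketone (five‑membered closure to an aromatic product), by the inertness of an isolated formamide to low‑valent titanium and by the general tolerance of aryl bromides to TiCl3/Zn at this temperature.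

Step 8
Reactants: 13 2,4‑bis(6‑bromo‑1H‑indol‑3‑yl)‑1‑SEM‑imidazole
Product: 14 nortopsentin A, 2,4‑bis(6‑bromo‑1H‑indol‑3‑yl)‑1H‑imidazole
Conditions: TBAF, ethylenediamine, THF, reflux; aq. NH4Cl
Reagents that add atoms: none
Why: Fluoride attacks silicon and the SEM group fragments (fluoride‑induced β‑elimination to fluorotrimethylsilane, ethene and formaldehyde, the last bound by ethylenediamine), freeing the imidazole N–H without touching the indoles or the aryl bromides.

**Compound list**

1 | 4‑iodo‑1H‑imidazole | Ic1c[nH]cn1 | starting material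
2 | 2‑(trimethylsilyl)ethoxymethyl chloride (SEMCl) | C[Si](C)(C)CCOCCl | starting material
3 | sodium 4‑iodoimidazol‑1‑ide | [Na+].Ic1c[n-]cn1 | intermediate (not isolated)
4 | 4‑iodo‑1‑{[2‑(trimethylsilyl)ethoxy]methyl}‑1H‑imidazole | C[Si](C)(C)CCOCn1cc(I)nc1 | intermediate
5 | 4‑bromo‑2‑fluorobenzaldehyde | O=Cc1ccc(Br)cc1F | starting material
6 | 2‑lithio‑4‑iodo‑1‑SEM‑imidazole | C[Si](C)(C)CCOCn1cc(I)nc1[Li] | intermediate (not isolated)
7 | (4‑bromo‑2‑fluorophenyl)(4‑iodo‑1‑SEM‑1H‑imidazol‑2‑yl)methanol, racemic | C[Si](C)(C)CCOCn1cc(I)nc1C(O)c1ccc(Br)cc1F | intermediate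
8 | chloromagnesium alkoxide of 7 carrying MgCl at imidazole C4 | C[Si](C)(C)CCOCn1cc([Mg]Cl)nc1C(O[Mg]Cl)c1ccc(Br)cc1F | intermediate (not isolated)
9 | 1‑SEM‑1H‑imidazole‑2,4‑diyl bis[(4‑bromo‑2‑fluorophenyl)methanol], diastereomer mixture | C[Si](C)(C)CCOCn1cc(C(O)c2ccc(Br)cc2F)nc1C(O)c1ccc(Br)cc1F | intermediate
10 | 1‑SEM‑1H‑imidazole‑2,4‑diyl bis[(4‑bromo‑2‑fluorophenyl)methanone] | C[Si](C)(C)CCOCn1cc(C(=O)c2ccc(Br)cc2F)nc1C(=O)c1ccc(Br)cc1F | intermediate
11 | 1‑SEM‑1H‑imidazole‑2,4‑diyl bis[(2‑amino‑4‑bromophenyl)methanone] | C[Si](C)(C)CCOCn1cc(C(=O)c2ccc(Br)cc2N)nc1C(=O)c1ccc(Br)cc1N | intermediate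
12 | 1‑SEM‑1H‑imidazole‑2,4‑diyl bis[(4‑bromo‑2‑formamidophenyl)methanone] | C[Si](C)(C)CCOCn1cc(C(=O)c2ccc(Br)cc2NC=O)nc1C(=O)c1ccc(Br)cc1NC=O | intermediate
13 | 2,4‑bis(6‑bromo‑1H‑indol‑3‑yl)‑1‑SEM‑1H‑imidazole | C[Si](C)(C)CCOCn1cc(-c2c[nH]c3cc(Br)ccc23)nc1-c1c[nH]c2cc(Br)ccc12 | intermediate
14 | nortopsentin A | Brc1ccc2c(-c3c[nH]c(-c4c[nH]c5cc(Br)ccc45)n3)c[nH]c2c1 | target

**Step count**

Total: 8 steps. Longest linear sequence: 8 steps (1 → 14).

**Steps most likely to fail, with fallbacks**

Step 7 (key step). The reduction may stop at ketone reduction without C–C coupling, may close only one of the two rings, or may be accompanied by reductive loss of bromine. The fallback forms the pyrrole rings by N1–C2 condensation instead and sets out from 11. A double Wittig reaction with excess methoxymethylenetriphenylphosphorane (from (methoxymethyl)triphenylphosphonium chloride and KHMDS, THF, 0 °C → rt) should give the bis(enol ether) 2,4‑bis[1‑(2‑amino‑4‑bromophenyl)‑2‑methoxyethenyl]‑1‑SEM‑imidazole F1 as an E/Z mixture. Brief treatment with aqueous HCl in THF at rt should hydrolyse each enol ether to the aldehyde, which condenses with the ortho amino group and aromatises with loss of methanol. The SEM group is expected to survive, so the sequence returns to the route at 13.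

Step 5. Displacement of fluoride by ammonia may be sluggish at a temperature the substrate tolerates, and ammonia may condense with the ketones. The fallback sets out from 10 and uses a stronger nitrogen nucleophile at lower temperature. NaN3 in DMSO at about 60 °C should give 1‑SEM‑imidazole‑2,4‑diyl bis[(2‑azido‑4‑bromophenyl)methanone] F2. Staudinger reduction with PPh3 in THF passes through the bis(iminophosphorane) 1‑SEM‑imidazole‑2,4‑diyl bis{[4‑bromo‑2‑(triphenylphosphoranylideneamino)phenyl]methanone} F3, which is hydrolysed with water at 50 °C. The sequence returns to the route at 11.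

Step 2. Lithiation next to the C–I bond may be accompanied by iodine migration or loss, or by metalation at C5. The fallback reverses the order of the two C–C bond formations and sets out from 4. Iodine–magnesium exchange (i‑PrMgCl, THF, 0 °C) gives 4‑(chloromagnesio)‑1‑SEM‑imidazole F4, which adds to 5 to give (4‑bromo‑2‑fluorophenyl)(1‑SEM‑1H‑imidazol‑4‑yl)methanol F5. Treatment of F5 with TMPMgCl·LiCl (2.2 equiv, THF, −20 → 0 °C) deprotonates the hydroxyl group and then magnesiates C2, giving the chloromagnesium alkoxide of F5 carrying MgCl at imidazole C2 F6. This mild base is chosen because it should not touch the aryl C–H between fluorine and bromine. Addition of F6 to 5 returns to the route at 9.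

**Further compounds**

F1 | step 7 | 2,4‑bis[1‑(2‑amino‑4‑bromophenyl)‑2‑methoxyethenyl]‑1‑SEM‑1H‑imidazole (E/Z mixture) | C[Si](C)(C)CCOCn1cc(C(=COC)c2ccc(Br)cc2N)nc1C(=COC)c1ccc(Br)cc1N
F2 | step 5 | 1‑SEM‑1H‑imidazole‑2,4‑diyl bis[(2‑azido‑4‑bromophenyl)methanone] | C[Si](C)(C)CCOCn1cc(C(=O)c2ccc(Br)cc2N=[N+]=[N-])nc1C(=O)c1ccc(Br)cc1N=[N+]=[N-]
F3 | step 5 | 1‑SEM‑1H‑imidazole‑2,4‑diyl bis{[4‑bromo‑2‑(triphenylphosphoranylideneamino)phenyl]methanone} | C[Si](C)(C)CCOCn1cc(C(=O)c2ccc(Br)cc2N=P(c2ccccc2)(c2ccccc2)c2ccccc2)nc1C(=O)c1ccc(Br)cc1N=P(c1ccccc1)(c1ccccc1)c1ccccc1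
F4 | step 2 | 4‑(chloromagnesio)‑1‑SEM‑1H‑imidazole | C[Si](C)(C)CCOCn1cc([Mg]Cl)nc1
F5 | step 2 | (4‑bromo‑2‑fluorophenyl)(1‑SEM‑1H‑imidazol‑4‑yl)methanol | C[Si](C)(C)CCOCn1cc(C(O)c2ccc(Br)cc2F)nc1
F6 | step 2 | chloromagnesium alkoxide of F5 carrying MgCl at imidazole C2 | C[Si](C)(C)CCOCn1cc(C(O[Mg]Cl)c2ccc(Br)cc2F)nc1[Mg]Cl
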